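**Retrosynthetic overview**

1. The target is the (−)-caryophyllene oxide core (cyclobutane ring A trans-fused to the nine-membered ring B, oxirane ring C on C4–C5, exocyclic methylene on C8) whose C11 carries the chain C12–C13–C14(OAc)–C15(OH)Me2.
2. Key disconnection C13–C14: a four-component nickel-hydride union of vinyl epoxide 4, aldehyde 7, AcBr and a hydrosilane makes the C13–C14 bond, the C14 stereocentre and the acetate in one operation.
3. Enabling feature: C14 is a secondary carbinol carbon carrying an acetate (a latent 1-bromoalkyl acetate from an aldehyde and AcBr), and C12–C13 is an unbranched two-carbon link on the fully substituted C11 of ring A. A C12=C13 vinyl group is therefore the only monosubstituted alkene, cannot chain-walk past C11, and differs from the 1,1-disubstituted C8 methylene on ring B.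
4. Vinyl epoxide 4 comes from chiral-pool (−)-caryophyllene oxide 1 (fifteen carbons, four stereocentres) by cytochrome P450 hydroxylation of the C11 methyl cis to H-1 (sets C11), oxidation and methylenation; aldehyde 7 comes from methyl 2-hydroxyisobutyrate.
5. Ring order: no ring is formed in the route; rings A, B and C are taken intact from 1, and the last step is a desilylation.

Key step: step 6

Remark (numbering): ring A = cyclobutane C1–C9–C10–C11, ring B = carbocycle C1 to C9, ring C = oxirane on C4–C5, C8 carries the methylene, the C11 side chain is C12–C13–C14–C15, and C12 is the C11 methyl carbon of 1 that is cis to H-1 (and cis-1,3 across ring A to the C9–C8 bond).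

**Step 1**
Reactants: 1 (−)-caryophyllene oxide
Product: 2 (11R)-12-hydroxycaryophyllene oxide
Conditions: cytochrome P450 monooxygenase (self-sufficient CYP102A1 variant chosen from a mutant panel for C12 hydroxylation, cell-free lysate), glucose dehydrogenase, D-glucose, NADP+ (cat.), air, KH2PO4/K2HPO4 buffer pH 8, 2% DMSO, 25 °C
Reagents that add atoms: dioxygen, O=O
Why: Cytochrome P450 C–H hydroxylation (hydrogen abstraction by the haem oxoiron species followed by oxygen rebound) is the known oxidative fate of the geminal methyl groups of this epoxide in microbial and mammalian metabolism, and the selected variant should bind 1 so that only the C11 methyl cis to H-1 reaches the iron, which turns C11 into a stereocentre (11R) under enzyme control and leaves the epoxide, the C8 methylene and C1, C4, C5 and C9 untouched.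

**Step 2**
Reactants: 2 (11R)-12-hydroxycaryophyllene oxide
Product: 3 C12 aldehyde (formyl group on C11)
Conditions: (n-Pr)4N[RuO4] (5 mol %), N-methylmorpholine N-oxide (1.5 equiv), 4 Å MS, CH2Cl2, rt
Reagents that add atoms: none
Why: Ley–Griffith oxidation converts the neopentyl-type primary alcohol into the aldehyde under neutral conditions that spare the acid-sensitive epoxide and the alkene, and since C11 bears no hydrogen the new stereocentre cannot epimerise.

**Step 3**
Reactants: 3 C12 aldehyde
Product: 4 vinyl epoxide (C12=C13 vinyl group on C11)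
Conditions: Ph3PCH3Br (1.5 equiv), KOt-Bu (1.4 equiv), THF, 0 °C → rt
Reagents that add atoms: methyltriphenylphosphonium bromide, C[P+](c1ccccc1)(c1ccccc1)c1ccccc1.[Br-]
Why: Wittig methylenation of the non-enolisable aldehyde with the unstabilised ylide should give the C12=C13 vinyl group cleanly, because the basic ylide attacks neither the trisubstituted epoxide nor any stereocentre.

**Step 4**
Reactants: 5 methyl 2-hydroxy-2-methylpropanoate
Product: 6 methyl 2-[(tert-butyldimethylsilyl)oxy]-2-methylpropanoate
Conditions: TBSOTf (1.2 equiv), 2,6-lutidine (1.5 equiv), CH2Cl2, 0 °C → rt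
Reagents that add atoms: tert-butyldimethylsilyl trifluoromethanesulfonate, CC(C)(C)[Si](C)(C)OS(=O)(=O)C(F)(F)F
Why: Silyl ether formation with the reactive silyl triflate and a hindered pyridine base is the standard way to protect a tertiary α-hydroxy ester, and no stereocentre is involved.

**Step 5**
Reactants: 6 methyl 2-[(tert-butyldimethylsilyl)oxy]-2-methylpropanoate
Product: 7 2-[(tert-butyldimethylsilyl)oxy]-2-methylpropanal
Conditions: i-Bu2AlH (1.1 equiv), CH2Cl2, −78 °C; MeOH, then aq. KNaC4H4O6
Reagents that add atoms: none
Why: Partial ester reduction with i-Bu2AlH at −78 °C stops at the aldehyde oxidation level for α-silyloxy esters until aqueous work-up, and no stereocentre is involved.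

**Step 6**
Reactants: 4 vinyl epoxide; 7 2-[(tert-butyldimethylsilyl)oxy]-2-methylpropanal
Product: 9 (14R)-acetate TBS ether (the target with 15-OTBS), via racemic bromo acetate 8 (not isolated)
Conditions: 7 (1.6 equiv), AcBr (1.5 equiv), ZnBr2 (1 mol %), CH2Cl2, −20 → 0 °C, solvent removed; then 4 (1.0 equiv), NiBr2(MeOCH2CH2OMe) (10 mol %), C2-symmetric chiral bis(oxazoline) ligand (12 mol %; the antipode that gives 14R, assigned beforehand on 3,3-dimethylbut-1-ene as model olefin), (EtO)3SiH (2.5 equiv), K3PO4·H2O (2.5 equiv), DMA/THF, 0 °C → rt
Reagents that add atoms: acetyl bromide, CC(=O)Br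
Why: AcBr adds across the C=O of 7 to give racemic 8, monovalent nickel abstracts its bromine to leave a planar α-acetoxyalkyl radical at C14, and the chiral nickel hydride generated from the divalent nickel bromide complex, (EtO)3SiH and K3PO4 inserts the C12=C13 vinyl group of 4 in the anti-Markovnikov sense; capture of the radical by the resulting primary alkylnickel and reductive elimination from trivalent nickel forge the C13–C14 bond. The closest known reaction type is the nickel-hydride-catalysed enantioconvergent hydroalkylation of terminal olefins with racemic 1-bromoalkyl esters made in the same flask from an aldehyde and an acyl bromide (four-component synthesis of esters of dialkyl carbinols). No ring is closed, and rings A, B and C pass through unchanged. The one new stereocentre, C14 (R), is set by the chiral bis(oxazoline) ligand on nickel in the radical capture and reductive elimination (catalyst control: both enantiomers of 8 converge through the planar radical, and the nearest substrate stereocentre, C11, lies three bonds away). The step needs chemoselectivity for the monosubstituted C12=C13 over the 1,1-disubstituted C8 methylene, linear regioselectivity and survival of the epoxide and of ring A: Ni–H insertion is much faster for the monosubstituted alkene, C11 bears no hydrogen so chain walking cannot pass C12 and the unhindered primary C13–Ni species is the one that couples, no radical is formed on the olefin partner so no cyclobutylcarbinyl radical can open ring A, and the medium is basic and free of AcBr because 7 is taken in excess over AcBr.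

**Step 7**
Reactants: 9 (14R)-acetate TBS ether
Product: 10 target, (1R,4R,5R,9S,11R,14R)-14-acetoxy-4,5-epoxy-15-hydroxy compound
Conditions: n-Bu4NF/AcOH (1:1, 3 equiv), THF, rt → 40 °C
Reagents that add atoms: none
Why: Fluoride-mediated silyl ether cleavage buffered with acetic acid should free the tertiary alcohol while the alkoxide is protonated before it can attack the neighbouring acetate, and neither the epoxide nor any stereocentre is exposed to strong acid or base.

**Compound list**

1 | (−)-caryophyllene oxide, (1R,4R,5R,9S) | C=C1CC[C@H]2O[C@]2(C)CC[C@@H]2[C@@H]1CC2(C)C | starting material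
2 | (11R)-12-hydroxycaryophyllene oxide: 1 with the C11 methyl cis to H-1 turned into CH2OH | C=C1CC[C@H]2O[C@]2(C)CC[C@@H]2[C@@H]1C[C@@]2(C)CO | intermediate
3 | (11R) C12 aldehyde: C11 carries CH3 and CHO, CHO cis to H-1 | C=C1CC[C@H]2O[C@]2(C)CC[C@@H]2[C@@H]1C[C@@]2(C)C=O | intermediate
4 | vinyl epoxide, (1R,4R,5R,9S,11S): C11 carries CH3 and CH=CH2 (C12=C13), vinyl cis to H-1 | C=C1CC[C@H]2O[C@]2(C)CC[C@@H]2[C@@H]1C[C@@]2(C)C=C | intermediate
5 | methyl 2-hydroxy-2-methylpropanoate | COC(=O)C(C)(C)O | starting material
6 | methyl 2-[(tert-butyldimethylsilyl)oxy]-2-methylpropanoate | COC(=O)C(C)(C)O[Si](C)(C)C(C)(C)C | intermediate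
7 | 2-[(tert-butyldimethylsilyl)oxy]-2-methylpropanal | CC(C)(C=O)O[Si](C)(C)C(C)(C)C | intermediate
8 | rac-1-bromo-2-[(tert-butyldimethylsilyl)oxy]-2-methylpropyl acetate | CC(=O)OC(Br)C(C)(C)O[Si](C)(C)C(C)(C)C | intermediate
9 | (14R)-14-acetoxy-15-[(tert-butyldimethylsilyl)oxy] compound: the target with the tertiary OH silylated | C=C1CC[C@H]2O[C@]2(C)CC[C@@H]2[C@@H]1C[C@@]2(C)CC[C@@H](OC(C)=O)C(C)(C)O[Si](C)(C)C(C)(C)C | intermediate
10 | target, (1R,4R,5R,9S,11R,14R): caryophyllene oxide core with C11 chain CH2CH2CH(OAc)C(CH3)2OH | C=C1CC[C@H]2O[C@]2(C)CC[C@@H]2[C@@H]1C[C@@]2(C)CC[C@@H](OC(C)=O)C(C)(C)O | target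

**Totals**

Total step count: 7. Longest linear sequence: 5 steps (steps 1, 2, 3, 6, 7).

**Steps most likely to fail**

Step 1. The hydroxylation may go to the wrong C–H bond (the other diastereotopic C11 methyl, the C4 methyl, allylic C7) or run on to the acid. The fallback sets out from 1 and comes back at 4; it moves the C–H oxidation to a ketone substrate and a ketone-binding enzyme family.
- Ozonolysis of the C8 methylene (O3, CH2Cl2/MeOH, −78 °C, then Me2S) should give the nor-ketone kobusone F1.
- F1 is hydroxylated by a P450 of the camphor 5-monooxygenase type (CYP101A1 variant with putidaredoxin and putidaredoxin reductase, NADH recycling) to give hydroxy ketone F2. The C8 carbonyl, hydrogen-bonded in the pocket as the camphor carbonyl is and lying cis-1,3 across ring A to the wanted methyl, should steer that methyl to the iron.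
- Oxidation with (n-Pr)4N[RuO4]/N-methylmorpholine N-oxide gives keto aldehyde F3.
- Double Wittig methylenation with excess Ph3P=CH2 (Ph3PCH3Br, KOt-Bu, THF, rt → 50 °C) installs the C8 methylene and the C12=C13 vinyl group together and returns to 4.

Step 6. The coupling may stall because the C14 radical is flanked by a fully substituted carbon, the enantioselectivity may erode, or the C8 methylene may be hydrometalated as well. The fallback sets out from 4 and comes back at 9; it makes the same C13–C14 bond by carbonyl addition and sets C14 by reagent-controlled reduction.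
- Chemoselective hydroboration of the vinyl group (pinacolborane, RhCl(PPh3)3 cat., THF) gives the primary pinacol boronate F4; oxidation (NaBO3·4H2O) gives the primary alcohol F5.
- Mesylation (MsCl, Et3N, CH2Cl2, 0 °C) gives mesylate F6, and NaI/NaHCO3 in acetone gives the primary iodide F7.
- Iodine–lithium exchange (t-BuLi, Et2O/pentane, −78 °C) gives the alkyllithium F8, which adds to aldehyde 7 to give the secondary alcohol F9 as a mixture of C14 epimers.
- Oxidation with (n-Pr)4N[RuO4]/N-methylmorpholine N-oxide gives ketone F10.
- Corey–Bakshi–Shibata reduction ((S)-2-methyl-CBS-oxazaborolidine, catecholborane, toluene, −78 °C; C(CH3)2OTBS as the large group) should give the (14R)-alcohol F11.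
- Acetylation (Ac2O, DMAP, Et3N, CH2Cl2) returns to 9.

Step 7. The acetyl group may migrate to the tertiary oxygen or be lost under fluoride, or the tertiary silyl ether may cleave too slowly. The fallback sets out from 9 and comes back at 10; it gives up keeping the acetate through the deprotection.
- Methanolysis of the acetate (K2CO3, MeOH) gives the hydroxy silyl ether F11, the same compound that the fallback for step 6 passes through.
- Unbuffered n-Bu4NF (THF, 50 °C), now with no acyl group to migrate, gives diol F12.
- Selective acetylation of the secondary hydroxyl (Ac2O, pyridine, cat. DMAP, CH2Cl2, 0 °C), which should leave the tertiary hydroxyl untouched, gives 10.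

**Further compounds**

F1 | step 1 | kobusone, the C8 nor-ketone of 1 | O=C1CC[C@H]2O[C@]2(C)CC[C@@H]2[C@@H]1CC2(C)C
F2 | step 1 | 12-hydroxykobusone, CH2OH on C11 cis to H-1 | O=C1CC[C@H]2O[C@]2(C)CC[C@@H]2[C@@H]1C[C@@]2(C)CO
F3 | step 1 | keto aldehyde, C8 ketone and C12 formyl group | O=C1CC[C@H]2O[C@]2(C)CC[C@@H]2[C@@H]1C[C@@]2(C)C=O
F4 | step 6 | C13 pinacol boronate of the core | C=C1CC[C@H]2O[C@]2(C)CC[C@@H]2[C@@H]1C[C@@]2(C)CCB1OC(C)(C)C(C)(C)O1
F5 | step 6 | C13 primary alcohol | C=C1CC[C@H]2O[C@]2(C)CC[C@@H]2[C@@H]1C[C@@]2(C)CCO
F6 | step 6 | C13 mesylate | C=C1CC[C@H]2O[C@]2(C)CC[C@@H]2[C@@H]1C[C@@]2(C)CCOS(C)(=O)=O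
F7 | step 6 | C13 primary iodide | C=C1CC[C@H]2O[C@]2(C)CC[C@@H]2[C@@H]1C[C@@]2(C)CCI
F8 | step 6 | C13 alkyllithium | C=C1CC[C@H]2O[C@]2(C)CC[C@@H]2[C@@H]1C[C@@]2(C)CC[Li]
F9 | step 6 | C14 secondary alcohol with 15-OTBS, mixture of C14 epimers | C=C1CC[C@H]2O[C@]2(C)CC[C@@H]2[C@@H]1C[C@@]2(C)CCC(O)C(C)(C)O[Si](C)(C)C(C)(C)C
F10 | step 6 | C14 ketone with 15-OTBS | C=C1CC[C@H]2O[C@]2(C)CC[C@@H]2[C@@H]1C[C@@]2(C)CCC(=O)C(C)(C)O[Si](C)(C)C(C)(C)C
F11 | step 6 | (14R)-alcohol with 15-OTBS | C=C1CC[C@H]2O[C@]2(C)CC[C@@H]2[C@@H]1C[C@@]2(C)CC[C@@H](O)C(C)(C)O[Si](C)(C)C(C)(C)C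
F12 | step 7 | (14R)-14,15-diol | C=C1CC[C@H]2O[C@]2(C)CC[C@@H]2[C@@H]1C[C@@]2(C)CC[C@@H](O)C(C)(C)O
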